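**Retrosynthetic overview**
1. Iridal comes from an eight-membered α,β-unsaturated lactone in which the C1 carbonyl is tied through the C3 oxygen to the C6 side chain; the tetrasubstituted C2=C7 alkene is endocyclic there and can only be Z (reduction, then allylic oxidation).
2. The lactone comes from a keto 2,2-dibromopropanoate by a new SmI2 Reformatsky–elimination that forms C2=C7.
3. The keto ester comes from a ketal-protected cyclohexanone carrying C6, C11 and C10; C10 is set by axial MeLi addition.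
4. That ketone comes from 7-methyl-1,4-dioxaspiro[4.5]dec-6-en-8-one by copper-catalysed asymmetric conjugate addition (C6), then trans enolate alkylation with homofarnesyl iodide (quaternary C11).
5. Ring order: the cyclohexane is bought; the only ring formed is the temporary eight-membered lactone (step 9), reopened in step 10.

Assumption: (3E,7E)-homofarnesol and 2,2-dibromopropanoic acid are taken as commercially available.
Abbreviations: homofarnesyl = (3E,7E)-4,8,12-trimethyltrideca-3,7,11-trien-1-yl; TBS-oxy = tert-butyldimethylsilyloxy; TMS-oxy = trimethylsilyloxy; atom labels C1–C13 in the Why lines follow iridal numbering (ring C6–C11, C7 bears C2, C1 = CHO, C3 = CH2OH).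

**Step 1**
Reactants: 1 1,4-dioxaspiro[4.5]dec-6-en-8-one
Product: 2 7-iodo-1,4-dioxaspiro[4.5]dec-6-en-8-one
Conditions: I2 (2 equiv), pyridine/CH2Cl2 1:1, 0 °C → rt
Reagents that add atoms: iodine, I-I
Why: α-Iodination of the enone (pyridine conjugate addition, iodination of the enolate, elimination) gives the alkenyl iodide needed for methylation; no stereocentre is formed.

**Step 2**
Reactants: 2 7-iodo-1,4-dioxaspiro[4.5]dec-6-en-8-one
Product: 3 7-methyl-1,4-dioxaspiro[4.5]dec-6-en-8-one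
Conditions: MeB(OH)2, Pd(dppf)Cl2 (5 mol %), K2CO3, dioxane/H2O, 80 °C
Reagents that add atoms: methylboronic acid, CB(O)O
Why: Suzuki–Miyaura coupling of the activated alkenyl iodide installs the future C11 methyl under basic conditions that leave the ketal intact; no stereocentre is formed.

**Step 3**
Reactants: 3 7-methyl-1,4-dioxaspiro[4.5]dec-6-en-8-one; 4 (3-bromopropoxy)(tert-butyl)dimethylsilane
Product: 7 (6S)-6-[3-(TBS-oxy)propyl]-7-methyl-8-(TMS-oxy)-1,4-dioxaspiro[4.5]dec-7-ene, via Grignard reagent 5 (not isolated), via magnesium enolate 6 (not isolated)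
Conditions: 4, Mg, THF, 40 °C; then 3, Cu(OTf)2 (5 mol %), trans-1,3-bis(2-methylphenyl)-4,5-diphenyl-4,5-dihydroimidazolium tetrafluoroborate (6 mol %; antipode fixed in a first run to give 6S), Et2O, −30 °C; then TMSCl, Et3N, DMPU, −30 °C → rt
Reagents that add atoms: magnesium, [Mg] (stays in 5 and 6 only); chlorotrimethylsilane, C[Si](C)(C)Cl
Why: Copper-catalysed asymmetric conjugate addition of a Grignard reagent to the 2-methylcyclohexenone sets C6 (6S) by catalyst control alone, since the ketal makes the enone achiral, and O-silylation of the magnesium enolate (silyl enol ether formation) fixes the enolate regiochemistry for step 5.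

**Step 4**
Reactants: 8 (3E,7E)-4,8,12-trimethyltrideca-3,7,11-trien-1-ol
Product: 9 (3E,7E)-1-iodo-4,8,12-trimethyltrideca-3,7,11-triene
Conditions: I2, PPh3, imidazole, CH2Cl2, 0 °C
Reagents that add atoms: iodine, I-I
Why: Appel-type iodination converts the primary homoallylic alcohol into the iodide by SN2 displacement without touching the E-alkenes.

**Step 5**
Reactants: 7 (6S)-6-[3-(TBS-oxy)propyl]-7-methyl-8-(TMS-oxy)-1,4-dioxaspiro[4.5]dec-7-ene; 9 (3E,7E)-1-iodo-4,8,12-trimethyltrideca-3,7,11-triene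
Product: 11 (6S,7S)-6-[3-(TBS-oxy)propyl]-7-homofarnesyl-7-methyl-1,4-dioxaspiro[4.5]decan-8-one, via lithium enolate 10 (not isolated)
Conditions: MeLi (1.05 equiv), THF, 0 °C; then HMPA, 9 (2 equiv), −40 → 0 °C
Reagents that add atoms: methyllithium, [Li]C (lithium stays in 10 only)
Why: Regiospecific lithium enolate generation from the silyl enol ether and SN2 C-alkylation, in which the C6 chain sits pseudoaxial to avoid A(1,2) strain with the enolate methyl so the iodide attacks the opposite face, gives quaternary C11 with homofarnesyl trans to the C6 chain (7S).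

**Step 6**
Reactants: 11 (6S,7S)-6-[3-(TBS-oxy)propyl]-7-homofarnesyl-7-methyl-1,4-dioxaspiro[4.5]decan-8-one
Product: 12 (6S,7S,8S)-6-[3-(TBS-oxy)propyl]-7-homofarnesyl-7,8-dimethyl-1,4-dioxaspiro[4.5]decan-8-ol
Conditions: MeLi (3 equiv), Et2O, −78 → 0 °C; then H2O
Reagents that add atoms: methyllithium, [Li]C
Why: 1,2-Addition of methyllithium by axial attack on the chair with the C6 chain equatorial and the C11 methyl axial, anti to that methyl (equatorial attack is blocked by it, and the flipped chair by the then axial C6 chain), puts the new methyl cis to homofarnesyl and the C10 hydroxyl cis to the C11 methyl (8S).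

**Step 7**
Reactants: 12 (6S,7S,8S)-6-[3-(TBS-oxy)propyl]-7-homofarnesyl-7,8-dimethyl-1,4-dioxaspiro[4.5]decan-8-ol
Product: 13 (2S,3S,4S)-3-homofarnesyl-4-hydroxy-2-(3-hydroxypropyl)-3,4-dimethylcyclohexan-1-one
Conditions: 0.5 M HCl, THF/H2O 4:1, rt, short contact time
Reagents that add atoms: water, O
Why: Mild acid hydrolysis removes the dioxolane (unmasking the C7 ketone) and the primary silyl ether in one operation, while the tertiary alcohol and trisubstituted alkenes tolerate dilute acid and the short contact time keeps the now enolisable C6 from epimerising.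

**Step 8**
Reactants: 13 (2S,3S,4S)-3-homofarnesyl-4-hydroxy-2-(3-hydroxypropyl)-3,4-dimethylcyclohexan-1-one; 14 2,2-dibromopropanoic acid
Product: 16 3-[(1S,2S,3S)-2-homofarnesyl-2,3-dimethyl-6-oxo-3-(TMS-oxy)cyclohexyl]propyl 2,2-dibromopropanoate, via hydroxy ester 15 (not isolated)
Conditions: 14 (1.2 equiv), DCC, DMAP (cat.), CH2Cl2, 0 °C; then N-(trimethylsilyl)imidazole, rt
Reagents that add atoms: N-(trimethylsilyl)imidazole, C[Si](C)(C)n1ccnc1
Why: Steglich esterification acylates only the primary alcohol, and silyl transfer then masks the tertiary alcohol so it cannot protonate the samarium enolate in step 9; no stereocentre changes.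

**Step 9**
Reactants: 16 3-[(1S,2S,3S)-2-homofarnesyl-2,3-dimethyl-6-oxo-3-(TMS-oxy)cyclohexyl]propyl 2,2-dibromopropanoate
Product: 19 (8R,9S,10S)-9-homofarnesyl-2,9,10-trimethyl-10-(TMS-oxy)-4-oxabicyclo[6.4.0]dodec-1-en-3-one, via samarium enolate 17 (not isolated), via samarium aldolate 18 (not isolated)
Conditions: SmI2 (5 equiv, 0.1 M in THF), syringe-pump addition of 16 over 6 h (final 0.003 M), −20 °C → rt, no proton source, no HMPA; then aq. NaHCO3
Reagents that add atoms: samarium diiodide, I[Sm]I (samarium and iodine stay in 17 and 18 only)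
Why: Proposed new method: an intramolecular samarium Reformatsky–β-elimination of a ketone-tethered 2,2-dibromopropanoate, in which two SmI2 reduce one C–Br to the trivalent samarium bromo-enolate 17, this adds to the C7 ketone in a samarium-templated medium-ring aldol to give 18, and two more SmI2 reduce the second C–Br so that the β-samariumoxy enolate expels oxide and forms C2=C7 regiospecifically; because this alkene is endocyclic in an eight-membered lactone it can only be cis, which places C1 on the C6 side (the Z geometry of iridal), and the closest known reactions are the intermolecular SmI2 aldol/β-elimination of dibromoacetates with aldehydes and the SmI2 Reformatsky macrolactonisation of bromoacyl oxo esters.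

**Step 10**
Reactants: 19 (8R,9S,10S)-9-homofarnesyl-2,9,10-trimethyl-10-(TMS-oxy)-4-oxabicyclo[6.4.0]dodec-1-en-3-one
Product: 21 (2Z)-2-[(2R,3S,4S)-3-homofarnesyl-4-hydroxy-2-(3-hydroxypropyl)-3,4-dimethylcyclohexylidene]propan-1-ol, via silyl ether diol 20 (not isolated)
Conditions: iBu2AlH (6 equiv), CH2Cl2, −78 → 0 °C; aq. potassium sodium tartrate; then K2CO3 (0.2 equiv), MeOH, rt
Reagents that add atoms: none
Why: Hydride 1,2-reduction of the α,β-unsaturated lactone opens the ring to the allylic alcohol (C1) and the primary alcohol (C3) with the tetrasubstituted alkene geometry retained, and base-catalysed methanolysis then removes the tertiary trimethylsilyl ether.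

**Step 11**
Reactants: 21 (2Z)-2-[(2R,3S,4S)-3-homofarnesyl-4-hydroxy-2-(3-hydroxypropyl)-3,4-dimethylcyclohexylidene]propan-1-ol
Product: 22 iridal, (2Z)-2-[(2R,3S,4S)-3-homofarnesyl-4-hydroxy-2-(3-hydroxypropyl)-3,4-dimethylcyclohexylidene]propanal
Conditions: MnO2 (25 equiv), CH2Cl2, rt, dark
Reagents that add atoms: none
Why: Allylic oxidation with MnO2 converts only the allylic primary alcohol into the aldehyde, leaving the saturated primary and tertiary alcohols, and the neutral dark conditions do not isomerise the Z-enal.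

**Compound list**
1 | 1,4-dioxaspiro[4.5]dec-6-en-8-one | O=C1C=CC2(CC1)OCCO2 | starting material
2 | 7-iodo-1,4-dioxaspiro[4.5]dec-6-en-8-one | O=C1CCC2(C=C1I)OCCO2 | intermediate
3 | 7-methyl-1,4-dioxaspiro[4.5]dec-6-en-8-one | CC1=CC2(CCC1=O)OCCO2 | intermediate
4 | (3-bromopropoxy)(tert-butyl)dimethylsilane | CC(C)(C)[Si](C)(C)OCCCBr | starting material
5 | [3-(TBS-oxy)propyl]magnesium bromide | CC(C)(C)[Si](C)(C)OCCC[Mg]Br | intermediate
6 | bromomagnesium (6S)-6-[3-(TBS-oxy)propyl]-7-methyl-1,4-dioxaspiro[4.5]dec-7-en-8-olate | CC1=C(O[Mg]Br)CCC2(OCCO2)[C@H]1CCCO[Si](C)(C)C(C)(C)C | intermediate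
7 | (6S)-6-[3-(TBS-oxy)propyl]-7-methyl-8-(TMS-oxy)-1,4-dioxaspiro[4.5]dec-7-ene | CC1=C(O[Si](C)(C)C)CCC2(OCCO2)[C@H]1CCCO[Si](C)(C)C(C)(C)C | intermediate
8 | (3E,7E)-4,8,12-trimethyltrideca-3,7,11-trien-1-ol (homofarnesol) | CC(C)=CCC/C(C)=C/CC/C(C)=C/CCO | starting material
9 | (3E,7E)-1-iodo-4,8,12-trimethyltrideca-3,7,11-triene (homofarnesyl iodide) | CC(C)=CCC/C(C)=C/CC/C(C)=C/CCI | intermediate
10 | lithium (6S)-6-[3-(TBS-oxy)propyl]-7-methyl-1,4-dioxaspiro[4.5]dec-7-en-8-olate | CC1=C(O[Li])CCC2(OCCO2)[C@H]1CCCO[Si](C)(C)C(C)(C)C | intermediate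
11 | (6S,7S)-6-[3-(TBS-oxy)propyl]-7-homofarnesyl-7-methyl-1,4-dioxaspiro[4.5]decan-8-one | CC(C)=CCC/C(C)=C/CC/C(C)=C/CC[C@@]1(C)[C@H](CCCO[Si](C)(C)C(C)(C)C)C2(OCCO2)CCC1=O | intermediate
12 | (6S,7S,8S)-6-[3-(TBS-oxy)propyl]-7-homofarnesyl-7,8-dimethyl-1,4-dioxaspiro[4.5]decan-8-ol | CC(C)=CCC/C(C)=C/CC/C(C)=C/CC[C@@]1(C)[C@H](CCCO[Si](C)(C)C(C)(C)C)C2(OCCO2)CC[C@]1(C)O | intermediate
13 | (2S,3S,4S)-3-homofarnesyl-4-hydroxy-2-(3-hydroxypropyl)-3,4-dimethylcyclohexan-1-one | CC(C)=CCC/C(C)=C/CC/C(C)=C/CC[C@@]1(C)[C@H](CCCO)C(=O)CC[C@]1(C)O | intermediate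
14 | 2,2-dibromopropanoic acid | CC(Br)(Br)C(O)=O | starting material
15 | 3-[(1S,2S,3S)-2-homofarnesyl-3-hydroxy-2,3-dimethyl-6-oxocyclohexyl]propyl 2,2-dibromopropanoate | CC(C)=CCC/C(C)=C/CC/C(C)=C/CC[C@@]1(C)[C@H](CCCOC(=O)C(C)(Br)Br)C(=O)CC[C@]1(C)O | intermediate
16 | 3-[(1S,2S,3S)-2-homofarnesyl-2,3-dimethyl-6-oxo-3-(TMS-oxy)cyclohexyl]propyl 2,2-dibromopropanoate | CC(C)=CCC/C(C)=C/CC/C(C)=C/CC[C@@]1(C)[C@H](CCCOC(=O)C(C)(Br)Br)C(=O)CC[C@]1(C)O[Si](C)(C)C | intermediate
17 | diiodosamarium bromo-enolate of 16 (ester unit C(OSmI2)=C(Br)CH3; ring stereocentres as in 16) | CC(C)=CCC/C(C)=C/CC/C(C)=C/CC[C@@]1(C)[C@H](CCCOC(O[Sm](I)I)=C(C)Br)C(=O)CC[C@]1(C)O[Si](C)(C)C | intermediate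
18 | (8S,9S,10S)-2-bromo-1-(diiodosamariooxy)-9-homofarnesyl-2,9,10-trimethyl-10-(TMS-oxy)-4-oxabicyclo[6.4.0]dodecan-3-one (C1 and C2 not assigned) | CC(C)=CCC/C(C)=C/CC/C(C)=C/CC[C@@]1(C)[C@@H]2CCCOC(=O)C(C)(Br)C2(O[Sm](I)I)CC[C@]1(C)O[Si](C)(C)C | intermediate
19 | (8R,9S,10S)-9-homofarnesyl-2,9,10-trimethyl-10-(TMS-oxy)-4-oxabicyclo[6.4.0]dodec-1-en-3-one (eight-membered unsaturated lactone, ring alkene cis) | CC(C)=CCC/C(C)=C/CC/C(C)=C/CC[C@@]1(C)[C@@H]2CCCOC(=O)/C(C)=C2/CC[C@]1(C)O[Si](C)(C)C | intermediate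
20 | (2Z)-2-[(2R,3S,4S)-3-homofarnesyl-2-(3-hydroxypropyl)-3,4-dimethyl-4-(TMS-oxy)cyclohexylidene]propan-1-ol | CC(C)=CCC/C(C)=C/CC/C(C)=C/CC[C@@]1(C)[C@H](CCCO)/C(=C(/C)CO)CC[C@]1(C)O[Si](C)(C)C | intermediate
21 | (2Z)-2-[(2R,3S,4S)-3-homofarnesyl-4-hydroxy-2-(3-hydroxypropyl)-3,4-dimethylcyclohexylidene]propan-1-ol | CC(C)=CCC/C(C)=C/CC/C(C)=C/CC[C@@]1(C)[C@H](CCCO)/C(=C(/C)CO)CC[C@]1(C)O | intermediate
22 | iridal, (2Z)-2-[(2R,3S,4S)-3-homofarnesyl-4-hydroxy-2-(3-hydroxypropyl)-3,4-dimethylcyclohexylidene]propanal; (6R,10S,11S) in iridal numbering | CC(C)=CCC/C(C)=C/CC/C(C)=C/CC[C@@]1(C)[C@H](CCCO)/C(=C(/C)C=O)CC[C@]1(C)O | target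

**Step count and risks**
Total step count: 11. Longest linear sequence: 10 steps (1 → 22 through steps 1, 2, 3, 5, 6, 7, 8, 9, 10, 11); step 4 is the one-step side branch.

The three steps most likely to fail:

Step 3 (asymmetric conjugate addition). The enone is hindered on both sides of the β-carbon (α-methyl, neighbouring ketal), so conversion or ee may be low. The fallback replaces asymmetric catalysis by resolution; it sets out from 3 and comes back at 12. The addition and silylation are run with achiral CuBr·SMe2 (5 mol %, no ligand) to give the racemic silyl enol ether F1. Alkylation as in step 5 gives the racemic trans ketone F2, and MeLi as in step 6 gives the racemic alcohol F3. F3 is resolved by preparative chiral supercritical-fluid chromatography, and the (6S,7S,8S) enantiomer is 12.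

Step 5 (enolate alkylation with an unactivated homoallylic iodide). E2 elimination of the iodide and proton transfer can outrun C-alkylation at the hindered tetrasubstituted enolate. The fallback builds the chain by sp3–sp2 cross-coupling; it sets out from 7 and comes back at 11. Commercial (E)-geranylacetone is converted with LiN(iPr)2 and ClP(O)(OEt)2 into diethyl (5E)-6,10-dimethylundeca-1,5,9-trien-2-yl phosphate F4. More LiN(iPr)2 eliminates this to (5E)-6,10-dimethylundeca-5,9-dien-1-yne F5. Cp2ZrCl2-catalysed carboalumination with AlMe3 followed by I2 gives (1E,5E)-1-iodo-2,6,10-trimethylundeca-1,5,9-triene F6. Enolate 10 (from 7 and MeLi) is added to phenyl vinyl sulfoxide (Michael addition, same trans selectivity) to give (6S,7S)-6-[3-(TBS-oxy)propyl]-7-methyl-7-[2-(phenylsulfinyl)ethyl]-1,4-dioxaspiro[4.5]decan-8-one F7. Thermolysis (toluene, 110 °C, CaCO3) expels benzenesulfenic acid to give (6S,7S)-7-ethenyl-6-[3-(TBS-oxy)propyl]-7-methyl-1,4-dioxaspiro[4.5]decan-8-one F8. Hydroboration with 9-BBN gives the B-alkyl-9-borabicyclo[3.3.1]nonane adduct F9. Suzuki–Miyaura coupling of F9 with F6 (Pd(dppf)Cl2, AsPh3, Cs2CO3, DMF/H2O) gives 11.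

Step 9 (the proposed new method). The medium-ring aldol onto a hindered ketone may be slow, and simple reduction of the C–Br bonds competes. The fallback uses known chemistry in separate stages; it sets out from 13 and comes back at 19. Steglich esterification of 13 with 2-bromopropanoic acid gives 3-[(1S,2S,3S)-2-homofarnesyl-3-hydroxy-2,3-dimethyl-6-oxocyclohexyl]propyl 2-bromopropanoate F10. N-(Trimethylsilyl)imidazole gives its TMS ether F11. The known SmI2 intramolecular Reformatsky reaction (2.5 equiv SmI2, THF, high dilution) closes the ring to the β-hydroxy lactone (8S,9S,10S)-9-homofarnesyl-1-hydroxy-2,9,10-trimethyl-10-(TMS-oxy)-4-oxabicyclo[6.4.0]dodecan-3-one F12. Trifluoroacetic anhydride and pyridine give its 1-trifluoroacetate F13. E1cB elimination with DBU gives the conjugated cis-ring alkene 19.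

**Further compounds**
F1 | step 3 | racemic 6-[3-(TBS-oxy)propyl]-7-methyl-8-(TMS-oxy)-1,4-dioxaspiro[4.5]dec-7-ene | CC1=C(O[Si](C)(C)C)CCC2(OCCO2)C1CCCO[Si](C)(C)C(C)(C)C
F2 | step 3 | racemic (6S*,7S*)-6-[3-(TBS-oxy)propyl]-7-homofarnesyl-7-methyl-1,4-dioxaspiro[4.5]decan-8-one | CC(C)=CCC/C(C)=C/CC/C(C)=C/CCC1(C)C(CCCO[Si](C)(C)C(C)(C)C)C2(OCCO2)CCC1=O
F3 | step 3 | racemic (6S*,7S*,8S*)-6-[3-(TBS-oxy)propyl]-7-homofarnesyl-7,8-dimethyl-1,4-dioxaspiro[4.5]decan-8-ol | CC(C)=CCC/C(C)=C/CC/C(C)=C/CCC1(C)C(CCCO[Si](C)(C)C(C)(C)C)C2(OCCO2)CCC1(C)O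
F4 | step 5 | diethyl (5E)-6,10-dimethylundeca-1,5,9-trien-2-yl phosphate | CC(C)=CCC/C(C)=C/CCC(=C)OP(=O)(OCC)OCC
F5 | step 5 | (5E)-6,10-dimethylundeca-5,9-dien-1-yne | CC(C)=CCC/C(C)=C/CCC#C
F6 | step 5 | (1E,5E)-1-iodo-2,6,10-trimethylundeca-1,5,9-triene | CC(C)=CCC/C(C)=C/CC/C(C)=C/I
F7 | step 5 | (6S,7S)-6-[3-(TBS-oxy)propyl]-7-methyl-7-[2-(phenylsulfinyl)ethyl]-1,4-dioxaspiro[4.5]decan-8-one (sulfur centre not assigned) | O=S(CC[C@@]1(C)[C@H](CCCO[Si](C)(C)C(C)(C)C)C2(OCCO2)CCC1=O)c1ccccc1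
F8 | step 5 | (6S,7S)-7-ethenyl-6-[3-(TBS-oxy)propyl]-7-methyl-1,4-dioxaspiro[4.5]decan-8-one | C=C[C@@]1(C)[C@H](CCCO[Si](C)(C)C(C)(C)C)C2(OCCO2)CCC1=O
F9 | step 5 | 9-{2-[(6S,7S)-6-[3-(TBS-oxy)propyl]-7-methyl-8-oxo-1,4-dioxaspiro[4.5]decan-7-yl]ethyl}-9-borabicyclo[3.3.1]nonane | B1(CC[C@@]3(C)[C@H](CCCO[Si](C)(C)C(C)(C)C)C4(OCCO4)CCC3=O)C2CCCC1CCC2
F10 | step 9 | 3-[(1S,2S,3S)-2-homofarnesyl-3-hydroxy-2,3-dimethyl-6-oxocyclohexyl]propyl 2-bromopropanoate (C–Br centre not assigned) | CC(C)=CCC/C(C)=C/CC/C(C)=C/CC[C@@]1(C)[C@H](CCCOC(=O)C(C)Br)C(=O)CC[C@]1(C)O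
F11 | step 9 | 3-[(1S,2S,3S)-2-homofarnesyl-2,3-dimethyl-6-oxo-3-(TMS-oxy)cyclohexyl]propyl 2-bromopropanoate | CC(C)=CCC/C(C)=C/CC/C(C)=C/CC[C@@]1(C)[C@H](CCCOC(=O)C(C)Br)C(=O)CC[C@]1(C)O[Si](C)(C)C
F12 | step 9 | (8S,9S,10S)-9-homofarnesyl-1-hydroxy-2,9,10-trimethyl-10-(TMS-oxy)-4-oxabicyclo[6.4.0]dodecan-3-one (C1 and C2 not assigned) | CC(C)=CCC/C(C)=C/CC/C(C)=C/CC[C@@]1(C)[C@@H]2CCCOC(=O)C(C)C2(O)CC[C@]1(C)O[Si](C)(C)C
F13 | step 9 | 1-trifluoroacetate of F12 | CC(C)=CCC/C(C)=C/CC/C(C)=C/CC[C@@]1(C)[C@@H]2CCCOC(=O)C(C)C2(OC(=O)C(F)(F)F)CC[C@]1(C)O[Si](C)(C)C
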